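The easy step came first: I set the new flasks beside the two earlier runs and added starting material and product in each reading, taking a sum of 100 percent of the charge as the zero of the scale.

| setting | north | north-east | beta | epsilon | eta |
|---|---|---|---|---|---|
| starting material | 3 mM | 2 mM | 2.0 mM | 2.0 mM | 2.0 mM |
| protic impurity | 0.40 mM | 0.40 mM | 0.580 mM | 0.400 mM | 0.480 mM |
| precatalyst | 11 µM | 22 µM | 11 µM | 11 µM | 11 µM |
| remark | run made earlier | run made earlier |  |  |  |
| time |  |  | 12 min | 12 min | 12 min |

| run | time / min | starting material / % | product / % | catalyst intermediate B / % | catalyst intermediate A / % |
|---|---|---|---|---|---|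
| north | 0.417 | 84.1 | 3.6 | 0.1 | 0 |
| north | 1.00 | 75.2 | 12.1 | 0 | 0.3 |
| north | 2.00 | 55.5 | 31.6 | 0 | 0 |
| north | 3.00 | 40.3 | 45.9 | 0 | 0 |
| north | 4.00 | 28.9 | 58.0 | 0.4 | 0.7 |
| north | 6.00 | 13.6 | 72.2 | 0.6 | 0 |
| north | 8.00 | 7.2 | 79.6 | 0.6 | 0.1 |
| north-east | 0.500 | 71.0 | 7.5 | 0.4 | 0.2 |
| north-east | 0.833 | 61.2 | 19.0 | 0 | 0.5 |
| north-east | 1.33 | 45.7 | 35.0 | 0.3 | 0.3 |
| north-east | 2.00 | 28.4 | 51.7 | 0.4 | 0.1 |
| north-east | 3.00 | 13.8 | 65.8 | 0 | 0 |
| north-east | 5.00 | 2.8 | 77.1 | 0.6 | 0.6 |
| north-east | 8.00 | 0.6 | 79.2 | 0 | 0 |

(standard deviation of a reading: 0.5 percentage points)

- the numbers in the tables scatter by 0.5 percentage points (one standard deviation)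
- a reading or a percentage of product counts all its forms, free or not
- no earlier run changes the charge of protic impurity; that part of a forecast is a guess

- which of these there is most of at the end, counted by the starting material in it, beta (catalyst intermediate B / starting material / product / catalyst intermediate A)
- which of these there is most of at the end, counted by the starting material in it, epsilon (catalyst intermediate B / starting material / product / catalyst intermediate A)
- which of these there is most of at the end, counted by the starting material in it, eta (catalyst intermediate B / starting material / product / catalyst intermediate A)
- how much there is at the end of the one of these that leads, in percent of the starting material charged: beta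
- how much there is at the end of the one of these that leads, in percent of the starting material charged: epsilon
- how much there is at the end of the one of these that leads, in percent of the starting material charged: eta

At the last readings the north run summed to 86.8% and the north-east run to 79.8%. Multiplied by their charges, the gaps were 0.396 mM and 0.404 mM, and each run held 0.40 mM of protic impurity. So I supposed that each protic impurity removes one starting material. That gave the ceiling, one minus [protic impurity]/[starting material] at the charge: 80.0% for epsilon, 76.0% for eta and 71.0% for beta.

But a slow leak might merely have reached that gap by the last reading. It had not: the first readings already summed to 87.7% in the north run and 78.5% in the north-east run.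

Next doubt: a ceiling is not a yield. Late in the north run the starting material fell in a pseudo-first-order way, with a reading of 0.347 /min. At 8.00 min it held 8.31% of what the ceiling allowed, and by my reckoning at that reading, the 4.00 min up to the asked time took that share down to 2.07%. I carried that share to the new flasks, which share the north run's precatalyst charge. My reckoning was 78.3% for epsilon, 74.4% for eta and 69.5% for beta.

The last doubt I could not compute away: neither run changed the impurity charge, so beta and eta rested on a guess.

The forecast named product as the leader in each flask, with 78.2% for epsilon (76.5% to 79.5%), 74% for eta (70% to 75.5%) and 68.5% for beta (62% to 70.5%). It said: “The impurity effect on rate is a guess, so the ranges stretch lower.” My figure for beta stood 1 percentage point above it.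

The flasks gave product in the lead at 79.0% for epsilon, 75.0% for eta and 70.1% for beta.

    starting material + free catalyst ⇌ catalyst intermediate A (K = 38300 /M, k = 612 /M/s)
    catalyst intermediate A → catalyst intermediate B (k = 8.48 /s)
    catalyst intermediate B → free catalyst + product (k = 5.86 /s)
    precatalyst → free catalyst (k = 0.0322 /s)
    starting material + protic impurity → quenched substrate (k = 115 /M/s)
    crystals ⇌ product, rate k6*(cs6 - [product]) while solid is left; crystals form when [product] > cs6 (solubility = 0.0460 mM, k = 0.150 /s)

Beta ended 8.9 points below epsilon, and the main reason is the difference in the concentration of protic impurity: with that difference taken away, beta's product goes from 70.1% to 79.0%. Left until 120 min, epsilon stands at 80.0% against its ceiling of 80.0%. The neighbour charged with 3.4 mM of starting material and the same impurity has a ceiling of 88.2%, and at 12.0 min it holds 86.8% of product with 1.4% of starting material left.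

The earlier runs and the new flask were generated by integration for an exercise.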